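- Whether more starting material pays in a flask can be read from two rates: the rate r at the present level S of starting material, and the ceiling rate V of that catalyst charge.

| flask | starting material | catalyst | target | time |
|---|---|---|---|---|
| Wednesday's | 100 mM | 1.00 mM |  |  |
| Sunday's | 40.0 mM | 1.00 mM |  |  |
| Friday's | 100 mM | 1.00 mM | 30.0 mM |  |
| Saturday's | 150 mM | 1.00 mM |  |  |
| Thursday's | 50.0 mM | 0.330 mM |  | 38 min |

- Wednesday's run (time / min: [target] / mM): 1.5: 2.7; 2.4: 5.6; 3.8: 7.3; 6.0: 12.0; 9.6: 19.0; 15: 27.4; 24: 43.8; 38: 63.9
- Sunday's run (time / min: [target] / mM): 1.5: 2.4; 2.4: 3.0; 3.8: 5.6; 6.0: 8.2; 9.6: 12.4; 15: 17.7; 24: 26.9; 38: 34.8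
- Friday's run (time / min: [target] / mM): 1.5: 32.2; 2.4: 34.1; 3.8: 37.4; 6.0: 42.2; 9.6: 48.7; 15: 58.1; 24: 73.5; 38: 93.3
- Saturday's run (time / min: [target] / mM): 1.5: 3.3; 2.4: 5.2; 3.8: 7.6; 6.0: 13.1; 9.6: 19.7; 15: 32.1; 24: 49.5; 38: 75.5

(each reading ± 0.5 mM)

- Overall: starting material -> target, with catalyst as catalyst.
- Constant volume, constant temperature.
- A reading of a species includes what of it is bound.
- An order is taken over about fifteen percent of the charge, up and down.

* reaction order in [starting material] at the outset, round the charge of the Wednesday's run, defined at two percent of the starting material turned into target (one fixed amount of target, the same in the runs compared)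
* the Sunday's run starts with 60.0 mM less of starting material than the Wednesday's run, and with no target. Compared where both hold the same amount of starting material, once fifteen percent of what the Sunday's run was charged with has turned into target, is the Sunday's run faster, slower or alike (within a tenth)?
* target in the Thursday's run at 38 min, as a share of the starting material charged

- Their ratio, the fill f = r/V, has its symmetric point at one half, and the level of starting material at that point is K, the half-saturation constant. If the rate follows a saturation curve, f = S/(K+S), and the order in starting material is 1 − f.
- Over the first 6.0 min, Sunday's run gains 1.37 mM min⁻¹ around 35.9 mM, and Saturday's run gains 2.18 mM min⁻¹ around 143 mM.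
- Saturday's level is 3.98 times Sunday's, yet its rate is 1.59 times Sunday's, which marks a ceiling. My straight line through S/r against S reads V = 2.73 mM min⁻¹ and K = 35.7 mM.
- Friday's run gains 63.3 mM by 38 min and Wednesday's run 63.9 mM, so target shows no effect on the rate. With f depending on S, I expect Sunday's and Wednesday's runs to be alike at equal S.
- At two percent turned, Wednesday's run holds 98.0 mM, which gives my order 0.267.
- Thursday's flask has a third of the catalyst. If V scales with catalyst, V = 0.900 mM min⁻¹, and a third of its charge turns by 34.6 min. The remaining minutes to 38 min add 1.47 mM, so my figure is 36.3%.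
- The forecast gives an order of 0.29, alike and 35.5%, its order above mine and its Thursday share below mine. Its reckoning takes “Km ≈ 40 mM” where mine takes K = 35.7 mM, and both take the rate as proportional to catalyst.

    catalyst + starting material ⇌ catalyst-substrate complex, settled at all times (13.30 M⁻¹)
    catalyst-substrate complex + catalyst → target + 2 catalyst (5334 M⁻¹ min⁻¹)
    starting material → target (0.01032 min⁻¹)
    2 starting material ⇌ idle substrate dimer, settled at all times (5.150 M⁻¹)

- Thursday's flask holds 33.5% of its charge at 38 min, which is 16.7 mM of target. Wednesday's order is 0.29, and Sunday's rate over Wednesday's at equal starting material is 1.0, so the two runs are alike. For Saturday's run, K and V put half the charge into target at 36.6 min, and the run itself comes to half at 37.6 min.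

The runs are calculated with constants of no real substance, noise included.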